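At 7.7 h the west run, charged with 120 mM of starting material, reads 82.6 mM of target, and you must decide whether the south-east flask, with 40.0 mM of starting material and 19.0 mM of free catalyst, goes ahead as written or gets more catalyst first.

| flask | starting material | coupling partner | free catalyst | target | time |
|---|---|---|---|---|---|
| west | 120 mM | 300 mM | 9.60 mM |  |  |
| north-east | 48.0 mM | 228 mM | 9.60 mM |  |  |
| north | 120 mM | 300 mM | 29.0 mM |  |  |
| south | 120 mM | 300 mM | 9.60 mM | 60.0 mM |  |
| south-east | 40.0 mM | 300 mM | 19.0 mM |  | 7.7 h |

| run | time / h | [target] / mM |
|---|---|---|
| west run | 0.31 | 25.5 |
| west run | 0.49 | 36.4 |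
| west run | 0.77 | 45.4 |
| west run | 1.2 | 53.1 |
| west run | 1.9 | 62.4 |
| west run | 3.1 | 70.3 |
| west run | 4.9 | 77.8 |
| west run | 7.7 | 82.6 |
| north-east run | 0.31 | 10.4 |
| north-east run | 0.49 | 14.1 |
| north-east run | 0.77 | 15.6 |
| north-east run | 1.2 | 18.9 |
| north-east run | 1.9 | 25.2 |
| north-east run | 3.1 | 29.0 |
| north-east run | 4.9 | 30.4 |
| north-east run | 7.7 | 33.3 |
| north run | 0.31 | 34.6 |
| north run | 0.49 | 43.9 |
| north run | 0.77 | 54.4 |
| north run | 1.2 | 66.3 |
| north run | 1.9 | 74.2 |
| north run | 3.1 | 81.5 |
| north run | 4.9 | 88.0 |
| north run | 7.7 | 92.9 |
| south run | 0.31 | 85.9 |
| south run | 0.49 | 96.4 |
| south run | 0.77 | 105.2 |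
| south run | 1.2 | 113.6 |
| south run | 1.9 | 122.3 |
| south run | 3.1 | 129.2 |
| south run | 4.9 | 135.7 |
| south run | 7.7 | 143.3 |

(scatter of a reading: 1 mM)

* the exponent of [free catalyst] in the starting rate at the charge of the west run (at the point where two percent of the starting material have become target)
* the north-east run starts with 72.0 mM less of starting material and of coupling partner than the west run, and with no target. Compared where both hold the same amount of starting material, once fifteen percent of what the north-east run was charged with has turned into target, is the north-east run faster, slower or alike (within a tenth)?
* target in the south-east run at 7.7 h, as a share of the starting material charged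

- Overall: starting material + coupling partner -> target, with free catalyst as catalyst.
- Constant volume, constant temperature.
- An order is taken over about fifteen percent of the charge, up and down.

Write Q for the starting material charged and S for what remains. In the west run at 7.7 h, ln(Q/S) stands at 1.17; call this the e-fold count L, the number of e-foldings of starting material a flask has achieved by a given time. It is worth carrying to the next flask, since at the same time the north-east run reads 1.18, and the south run, with its added target subtracted, reads 1.18. Catalyst moves it more weakly than you might hope: the north run, with 29.0 mM against 9.60 mM, reads 1.49, which is an exponent of 0.221.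

Time also buys less and less. The west run has L = 0.584 by 1.2 h, and near 3.1 h to 4.9 h, holding about as much starting material as the north-east charge, it gains 0.0909 h⁻¹. The fresh north-east run gains 0.788 h⁻¹ over its first reading, which is faster than that west stretch.

My own reckoning carries that exponent to the south-east catalyst and gives L = 1.36, or 74.2% of the charge. So I would run the recipe as written and add no catalyst.

The forecast gives an exponent of 0.35 (0.15 to 0.75), calls the north-east run faster, and puts the south-east run at 75% (71% to 79%), a little above my share. Its reading of the fade is “so the catalyst is dying with time”.

The simulation gives an exponent of 0.26, the north-east run faster, and 80.9% in the south-east run.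

    2 free catalyst ⇌ catalyst dimer, settled at all times (1290 L mol⁻¹)
    free catalyst + starting material + coupling partner → target + free catalyst (972.0 L² mol⁻² h⁻¹)
    starting material + coupling partner → target (1.980 L mol⁻¹ h⁻¹)
    2 coupling partner → lost reagent (3.456 L mol⁻¹ h⁻¹)

That share is L = 1.65 for the south-east run, against 1.17 for the west run and my 1.36. What stands between the south-east run and full conversion is the step taking two coupling partner to lost reagent: at 300 mM the first half-life of the coupling partner by this step alone is 0.482 h, and without that step the south-east run reaches >99.9%.

Readings and results are simulated for an exercise; scatter was added.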